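**Strategy**

Ring A is a fully substituted acylphloroglucinol in which the aroyl-bearing C3 lies between the C2 and C4 hydroxyls and para to the C6 methoxyl, the oxygen pattern a 3,5,7-triketo acid gives on Claisen ring closure. Everything therefore rests on the ring-A C3–C4 bond. In one operation Mg(OMe)2 opens a 4-methoxy-2-pyrone, lets the aroylmethyl carbon acylate the former lactone carbonyl, aromatises ring A and frees the ring-B phenol. The precursor is an (R)-6-(aroylmethyl)-4-methoxy-3-prenyl-2-pyrone with the branched side chain on pyrone C5 and ring B as a silyl ether, so every ring-A substituent and the stereocentre are set before the benzene ring is made.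

Key step: step 11

Remark on the chemistry: the lipase is taken to acylate the (R)-alcohol faster, as expected for 2-isopropenyl primary alcohols of this type, and ring B is carried as a silyl ether so that no acid is needed once the prenylated ring-A diphenol exists; ring-A atoms are numbered C1 (side chain), C2 (OH), C3 (aroyl), C4 (OH), C5 (prenyl), C6 (OMe).

**Route**

Step 1
Reactants: 1 methyl 3-methylbut-2-enoate; 2 4-bromo-2-methylbut-1-ene
Product: 3 methyl 5-methyl-2-(prop-1-en-2-yl)hex-5-enoate (racemic)
Conditions: LiN(iPr)2 (1.1 equiv), THF–DMPU, −78 °C; then 2, −78 °C → rt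
Reagents that add atoms: none
Why: Deconjugative α-alkylation of the lithium dienolate of a 3,3-dimethylacrylate, which reacts with the primary bromide at its α-carbon, moves the double bond out of conjugation and creates the branched carbon as a racemate.

Step 2
Reactants: 3 methyl 5-methyl-2-(prop-1-en-2-yl)hex-5-enoate (racemic)
Product: 4 5-methyl-2-(prop-1-en-2-yl)hex-5-en-1-ol (racemic)
Conditions: LiAlH4, Et2O, 0 °C
Reagents that add atoms: none
Why: Hydride reduction of the ester with LiAlH4 at 0 °C should give the primary alcohol without moving the β,γ-double bond into conjugation.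

Step 3
Reactants: 4 5-methyl-2-(prop-1-en-2-yl)hex-5-en-1-ol (racemic)
Product: 5 (2S)-5-methyl-2-(prop-1-en-2-yl)hex-5-en-1-ol
Conditions: immobilised Candida antarctica lipase B, vinyl acetate, tert-butyl methyl ether, rt, run past half conversion; chromatographic separation from the (R)-acetate
Reagents that add atoms: none
Why: Lipase-catalysed kinetic resolution by irreversible transesterification, in which the (R)-alcohol should be acetylated faster, so that carrying the reaction beyond half conversion should leave the (S)-alcohol in high enantiomeric purity and thereby fix the only stereocentre of the target.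

Step 4
Reactants: 5 (2S)-5-methyl-2-(prop-1-en-2-yl)hex-5-en-1-ol
Product: 6 (3S)-3-(iodomethyl)-2,6-dimethylhepta-1,6-diene
Conditions: PPh3, I2, imidazole, CH2Cl2, 0 °C → rt
Reagents that add atoms: iodine, II
Why: Appel-type iodination in which iodide displaces the alkoxyphosphonium group by SN2 at the CH2 carbon, so the neighbouring stereocentre keeps its arrangement and its S descriptor.

Step 5
Reactants: 6 (3S)-3-(iodomethyl)-2,6-dimethylhepta-1,6-diene; 7 acetylacetone
Product: 8 3-[(2R)-5-methyl-2-(prop-1-en-2-yl)hex-5-en-1-yl]pentane-2,4-dione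
Conditions: 7 (3 equiv), K2CO3, butan-2-one, reflux
Reagents that add atoms: none
Why: SN2 C-alkylation of the potassium enolate of acetylacetone, a soft and weakly basic nucleophile that should substitute the β-branched homoallylic iodide without E2 elimination, while the stereocentre, not being the reacting carbon, changes only its descriptor from S to R through the new substituent priorities.

Step 6
Reactants: 8 3-[(2R)-5-methyl-2-(prop-1-en-2-yl)hex-5-en-1-yl]pentane-2,4-dione
Product: 10 4-hydroxy-6-methyl-5-[(2R)-5-methyl-2-(prop-1-en-2-yl)hex-5-en-1-yl]-2H-pyran-2-one, via diketo acid 9 (not isolated)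
Conditions: LiN(iPr)2 (2.3 equiv), THF, −78 → 0 °C; CO2 gas, −78 °C; 1 M HCl, 0 °C; crude acid 9 treated at once with 1,1'-carbonyldiimidazole, THF, 0 °C → rt
Reagents that add atoms: carbon dioxide, O=C=O
Why: Carboxylation of the 1,3-dianion of the β-diketone at its terminal carbanion, followed by lactonisation of the resulting 3,5-dioxo acid through its acyl imidazolide (attack of the C5 enol oxygen on the activated carboxyl), is the established two-stage route from a β-diketone to a 4-hydroxy-6-methyl-2-pyrone and leaves the remote stereocentre untouched.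

Step 7
Reactants: 10 4-hydroxy-6-methyl-5-[(2R)-5-methyl-2-(prop-1-en-2-yl)hex-5-en-1-yl]-2H-pyran-2-one
Product: 11 4-hydroxy-6-methyl-3-(3-methylbut-2-en-1-yl)-5-[(2R)-5-methyl-2-(prop-1-en-2-yl)hex-5-en-1-yl]-2H-pyran-2-one
Conditions: 3-methylbut-2-en-1-yl acetate, Pd(PPh3)4 (5 mol %), DBU, toluene, 60 °C
Reagents that add atoms: 3-methylbut-2-en-1-yl acetate (prenyl acetate), CC(=O)OCC=C(C)C
Why: Tsuji–Trost allylation with a zerovalent palladium catalyst, in which the acidic hydroxypyrone (as its DBU salt) should attack the 1,1-dimethylallyl palladium complex at the unsubstituted terminus through pyrone C3, its only nucleophilic carbon, while any O-prenyl ether re-ionises on the catalyst and is funnelled to the C-prenyl product.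

Step 8
Reactants: 11 4-hydroxy-6-methyl-3-(3-methylbut-2-en-1-yl)-5-[(2R)-5-methyl-2-(prop-1-en-2-yl)hex-5-en-1-yl]-2H-pyran-2-one
Product: 12 4-methoxy-6-methyl-3-(3-methylbut-2-en-1-yl)-5-[(2R)-5-methyl-2-(prop-1-en-2-yl)hex-5-en-1-yl]-2H-pyran-2-one
Conditions: Me2SO4, K2CO3, acetone, reflux
Reagents that add atoms: dimethyl sulfate, COS(=O)(=O)OC
Why: O-methylation of the pyronate anion with dimethyl sulfate under K2CO3 in acetone should take place mainly at the C4 oxygen, giving the 4-methoxy-2-pyrone that locks the future C6 methoxyl of ring A, and any 2-methoxy-4-pyrone isomer would be removed by chromatography.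

Step 9
Reactants: 13 methyl 3-hydroxybenzoate
Product: 14 methyl 3-[(tert-butyldimethylsilyl)oxy]benzoate
Conditions: TBSCl, imidazole, DMF, rt
Reagents that add atoms: tert-butyldimethylsilyl chloride, CC(C)(C)[Si](C)(C)Cl
Why: Silyl ether formation masks the phenol as a group that survives the amide base of step 10 and is removed by basic methanol in step 11.

Step 10
Reactants: 12 4-methoxy-6-methyl-3-(3-methylbut-2-en-1-yl)-5-[(2R)-5-methyl-2-(prop-1-en-2-yl)hex-5-en-1-yl]-2H-pyran-2-one; 14 methyl 3-[(tert-butyldimethylsilyl)oxy]benzoate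
Product: 15 6-{2-[3-(tert-butyldimethylsilyloxy)phenyl]-2-oxoethyl}-4-methoxy-3-(3-methylbut-2-en-1-yl)-5-[(2R)-5-methyl-2-(prop-1-en-2-yl)hex-5-en-1-yl]-2H-pyran-2-one
Conditions: LiN(SiMe3)2 (2.2 equiv), THF, −78 °C; then 14, −78 → 0 °C; aqueous NH4Cl
Reagents that add atoms: none
Why: Crossed Claisen condensation in which the amide base removes a proton from the 6-methyl group, the vinylogous acidic position of the pyrone dienoate, and the anion is acylated by ester 14, the second equivalent of base converting the β-keto pyrone into its enolate as it forms and so preventing a second acylation.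

Step 11
Reactants: 15 6-{2-[3-(tert-butyldimethylsilyloxy)phenyl]-2-oxoethyl}-4-methoxy-3-(3-methylbut-2-en-1-yl)-5-[(2R)-5-methyl-2-(prop-1-en-2-yl)hex-5-en-1-yl]-2H-pyran-2-one
Product: 18 (3-hydroxyphenyl){2,6-dihydroxy-4-methoxy-3-(3-methylbut-2-en-1-yl)-5-[(2R)-5-methyl-2-(prop-1-en-2-yl)hex-5-en-1-yl]phenyl}methanone (target CNP0139402.2), via ring-opened methyl ester 16 (not isolated), via silyl-protected benzophenone 17 (not isolated)
Conditions: Mg(OMe)2 (excess), MeOH, reflux until ring closure and desilylation are complete; then cold 0.5 M HCl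
Reagents that add atoms: none
Why: Addition of methoxide at pyrone C2 (the future ring-A C4) cleaves the lactone C–O bond and gives the acyclic methyl ester 16, a (2E)-β-methoxyacrylate whose ester group and diketone arm are held cis across the old pyrone C3=C4 bond. Deprotonation between the two ketones gives a magnesium chelate whose central carbon (the future C3) adds to the ester carbonyl in a 6-exo-trig closure of Claisen (Dieckmann) type, after which loss of methoxide and enolisation of the cyclic triketone should deliver the aromatic ring A of 17. The closest known reaction type is the Mg(OMe)2-mediated conversion of 6-(2-oxoalkyl)-2-pyrones and the corresponding triketo esters into acylphloroglucinols. No stereocentre is formed, and the (R) centre of the side chain is not enolisable and is not touched. The selectivity required is carbon acylation over aldol-type closure or attack through enol oxygen: the ester α-carbon (old pyrone C3) is a fully substituted enol-ether carbon that cannot act as a nucleophile, the magnesium chelate presents the diketone carbon to the ester, and aromatisation makes the closure irreversible. Basic methanol at reflux should also cleave the aryl silyl ether of ring B, so the target is released in the same operation.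

**Compound list**

1 | methyl 3-methylbut-2-enoate | COC(=O)C=C(C)C | starting material
2 | 4-bromo-2-methylbut-1-ene | C=C(C)CCBr | starting material
3 | methyl 5-methyl-2-(prop-1-en-2-yl)hex-5-enoate (racemic) | COC(=O)C(CCC(C)=C)C(C)=C | intermediate
4 | 5-methyl-2-(prop-1-en-2-yl)hex-5-en-1-ol (racemic) | OCC(CCC(C)=C)C(C)=C | intermediate
5 | (2S)-5-methyl-2-(prop-1-en-2-yl)hex-5-en-1-ol | C=C(C)CC[C@H](CO)C(=C)C | intermediate
6 | (3S)-3-(iodomethyl)-2,6-dimethylhepta-1,6-diene | C=C(C)CC[C@H](CI)C(=C)C | intermediate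
7 | acetylacetone (pentane-2,4-dione) | CC(=O)CC(C)=O | starting material
8 | 3-[(2R)-5-methyl-2-(prop-1-en-2-yl)hex-5-en-1-yl]pentane-2,4-dione | C=C(C)CC[C@H](CC(C(C)=O)C(C)=O)C(=C)C | intermediate
9 | 3,5-dioxo-4-[(2R)-5-methyl-2-(prop-1-en-2-yl)hex-5-en-1-yl]hexanoic acid (not isolated; C4 is enolisable and not defined) | C=C(C)CC[C@H](CC(C(C)=O)C(=O)CC(=O)O)C(=C)C | intermediate
10 | 4-hydroxy-6-methyl-5-[(2R)-5-methyl-2-(prop-1-en-2-yl)hex-5-en-1-yl]-2H-pyran-2-one | C=C(C)CC[C@H](CC1=C(C)OC(=O)C=C1O)C(=C)C | intermediate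
11 | 4-hydroxy-6-methyl-3-(3-methylbut-2-en-1-yl)-5-[(2R)-5-methyl-2-(prop-1-en-2-yl)hex-5-en-1-yl]-2H-pyran-2-one | C=C(C)CC[C@H](CC1=C(C)OC(=O)C(CC=C(C)C)=C1O)C(=C)C | intermediate
12 | 4-methoxy-6-methyl-3-(3-methylbut-2-en-1-yl)-5-[(2R)-5-methyl-2-(prop-1-en-2-yl)hex-5-en-1-yl]-2H-pyran-2-one | C=C(C)CC[C@H](CC1=C(C)OC(=O)C(CC=C(C)C)=C1OC)C(=C)C | intermediate
13 | methyl 3-hydroxybenzoate | COC(=O)c1cccc(O)c1 | starting material
14 | methyl 3-[(tert-butyldimethylsilyl)oxy]benzoate | COC(=O)c1cccc(O[Si](C)(C)C(C)(C)C)c1 | intermediate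
15 | 6-{2-[3-(tert-butyldimethylsilyloxy)phenyl]-2-oxoethyl}-4-methoxy-3-(3-methylbut-2-en-1-yl)-5-[(2R)-5-methyl-2-(prop-1-en-2-yl)hex-5-en-1-yl]-2H-pyran-2-one | C=C(C)CC[C@H](CC1=C(CC(=O)c2cccc(O[Si](C)(C)C(C)(C)C)c2)OC(=O)C(CC=C(C)C)=C1OC)C(=C)C | intermediate
16 | methyl (2E,4Z)-7-{3-[(tert-butyldimethylsilyl)oxy]phenyl}-5-hydroxy-3-methoxy-2-(3-methylbut-2-en-1-yl)-4-[(2R)-5-methyl-2-(prop-1-en-2-yl)hex-5-en-1-yl]-7-oxohepta-2,4-dienoate (not isolated; present as its magnesium enolate, drawn as the dienol that ring opening gives) | COC(=O)/C(CC=C(C)C)=C(OC)\C(C[C@@H](CCC(C)=C)C(C)=C)=C(O)\CC(=O)c1cccc(O[Si](C)(C)C(C)(C)C)c1 | intermediate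
17 | {3-[(tert-butyldimethylsilyl)oxy]phenyl}{2,6-dihydroxy-4-methoxy-3-(3-methylbut-2-en-1-yl)-5-[(2R)-5-methyl-2-(prop-1-en-2-yl)hex-5-en-1-yl]phenyl}methanone (not isolated) | C=C(C)CC[C@H](Cc1c(O)c(C(=O)c2cccc(O[Si](C)(C)C(C)(C)C)c2)c(O)c(CC=C(C)C)c1OC)C(=C)C | intermediate
18 | (3-hydroxyphenyl){2,6-dihydroxy-4-methoxy-3-(3-methylbut-2-en-1-yl)-5-[(2R)-5-methyl-2-(prop-1-en-2-yl)hex-5-en-1-yl]phenyl}methanone (CNP0139402.2) | C=C(C)CC[C@H](Cc1c(O)c(C(=O)c2cccc(O)c2)c(O)c(CC=C(C)C)c1OC)C(=C)C | target

**Summary**

Total step count: 11. Longest linear sequence: 10 steps (steps 1 to 8, 10 and 11); step 9 is a one-step branch.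

Steps most likely to fail:

1. Step 11. The ester of the ring-opened intermediate is a weak acceptor, and the enolate form of 15 may resist methoxide addition. Reclosure to the pyrone, retro-Claisen loss of the aroyl group or closure through enol oxygen may therefore outpace carbon acylation. The fallback sets out from 11 and comes back at 18: the same C3–C4 closure is run in the non-methylated series and the methyl ether is made afterwards. The dianion of 11 (LiN(iPr)2, 3.2 equiv, THF, −78 °C) is acylated with 14 to give 6-{2-[3-(tert-butyldimethylsilyloxy)phenyl]-2-oxoethyl}-4-hydroxy-3-(3-methylbut-2-en-1-yl)-5-[(2R)-5-methyl-2-(prop-1-en-2-yl)hex-5-en-1-yl]-2H-pyran-2-one F1. Mg(OMe)2 in refluxing methanol should then convert this 4-hydroxy-pyrone, the substrate type closest to precedent for the ring transformation, with loss of the silyl group into (3-hydroxyphenyl){2,4,6-trihydroxy-3-(3-methylbut-2-en-1-yl)-5-[(2R)-5-methyl-2-(prop-1-en-2-yl)hex-5-en-1-yl]phenyl}methanone F2. Its C6 hydroxyl is the only ring-A hydroxyl not hydrogen-bonded to the ketone and the most acidic phenol of the molecule, so one equivalent of Me2SO4 with K2CO3 in acetone should methylate it selectively to give 18.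

2. Step 3. The lipase may discriminate poorly between the enantiomers or prefer the wrong one, which would cost most of the material or leave the alcohol enantiomerically impure. The fallback sets out from 3 and comes back at 5: covalent diastereomers are separated instead. Ester 3 is saponified (LiOH, THF–water) to 5-methyl-2-(prop-1-en-2-yl)hex-5-enoic acid (racemic) F3. Its pivalic mixed anhydride (pivaloyl chloride, Et3N, THF, −20 °C) is coupled with (S)-4-benzyl-1,3-oxazolidin-2-one and LiCl. The two imides, (4S)-4-benzyl-3-[(2S)-5-methyl-2-(prop-1-en-2-yl)hex-5-enoyl]-1,3-oxazolidin-2-one F4 and (4S)-4-benzyl-3-[(2R)-5-methyl-2-(prop-1-en-2-yl)hex-5-enoyl]-1,3-oxazolidin-2-one F5, are separated by chromatography. LiBH4 (Et2O, water 1 equiv, 0 °C) reduces the first to 5 with recovery of the auxiliary.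

3. Step 7. Regiocontrol in the allylation may be lost: attack at the tertiary terminus would give the reverse-prenyl isomer, O-allylation may not revert, or a second allylation may occur at pyrone C3. The fallback sets out from 10 and comes back at 12, bypassing 11: the prenyl group is introduced by cross-coupling. N-Bromosuccinimide (CH2Cl2, 0 °C) should brominate the enolic pyrone C3, far more nucleophilic than the isolated alkenes, to give 3-bromo-4-hydroxy-6-methyl-5-[(2R)-5-methyl-2-(prop-1-en-2-yl)hex-5-en-1-yl]-2H-pyran-2-one F6. O-Methylation (Me2SO4, K2CO3, acetone) gives 3-bromo-4-methoxy-6-methyl-5-[(2R)-5-methyl-2-(prop-1-en-2-yl)hex-5-en-1-yl]-2H-pyran-2-one F7. Stille coupling with Bu3SnCH2CH=CMe2 (Pd(PPh3)4, DMF, 80 °C) gives 12.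

**Further compounds**

F1 | step 11 | 6-{2-[3-(tert-butyldimethylsilyloxy)phenyl]-2-oxoethyl}-4-hydroxy-3-(3-methylbut-2-en-1-yl)-5-[(2R)-5-methyl-2-(prop-1-en-2-yl)hex-5-en-1-yl]-2H-pyran-2-one | C=C(C)CC[C@H](CC1=C(CC(=O)c2cccc(O[Si](C)(C)C(C)(C)C)c2)OC(=O)C(CC=C(C)C)=C1O)C(=C)C
F2 | step 11 | (3-hydroxyphenyl){2,4,6-trihydroxy-3-(3-methylbut-2-en-1-yl)-5-[(2R)-5-methyl-2-(prop-1-en-2-yl)hex-5-en-1-yl]phenyl}methanone | C=C(C)CC[C@H](Cc1c(O)c(C(=O)c2cccc(O)c2)c(O)c(CC=C(C)C)c1O)C(=C)C
F3 | step 3 | 5-methyl-2-(prop-1-en-2-yl)hex-5-enoic acid (racemic) | OC(=O)C(CCC(C)=C)C(C)=C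
F4 | step 3 | (4S)-4-benzyl-3-[(2S)-5-methyl-2-(prop-1-en-2-yl)hex-5-enoyl]-1,3-oxazolidin-2-one | C=C(C)CC[C@H](C(=O)N1[C@@H](Cc2ccccc2)COC1=O)C(=C)C
F5 | step 3 | (4S)-4-benzyl-3-[(2R)-5-methyl-2-(prop-1-en-2-yl)hex-5-enoyl]-1,3-oxazolidin-2-one | C=C(C)CC[C@@H](C(=O)N1[C@@H](Cc2ccccc2)COC1=O)C(=C)C
F6 | step 7 | 3-bromo-4-hydroxy-6-methyl-5-[(2R)-5-methyl-2-(prop-1-en-2-yl)hex-5-en-1-yl]-2H-pyran-2-one | C=C(C)CC[C@H](CC1=C(C)OC(=O)C(Br)=C1O)C(=C)C
F7 | step 7 | 3-bromo-4-methoxy-6-methyl-5-[(2R)-5-methyl-2-(prop-1-en-2-yl)hex-5-en-1-yl]-2H-pyran-2-one | C=C(C)CC[C@H](CC1=C(C)OC(=O)C(Br)=C1OC)C(=C)C
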